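**Plan**

1. Prostanoid numbering is used (C1 acid, C6 ketone, ring C8–C12, carbinols C9, C11, C15). The ring carbinol carbon C9 and the C6 carbonyl stand 1,4 to each other across C8–C7. This γ-oxygenated carbonyl is the retron of a conjugate acylation, so the cyclopentane is cut at C8–C9: a C9 aldehyde, as acyl-anion equivalent, adds to C8 of a C7=C8 enoate whose ester carbon is C6.
2. Further cuts: C5–C6 (C1–C5 as an ortho-ester-masked alkyllithium onto a C6 lactone), C13=C14 (cross-metathesis with (S)-oct-1-en-3-ol), C11–C12 (allylboration of 3-silyloxypropanal by a dienylboronate made from ethyl sorbate).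
3. Forward: allylboration joins the acyclic C6–C14 chain; a carbene-catalysed Stetter reaction closes the cyclopentanone, the only carbocycle; hydride reduction closes a temporary γ-lactone (O9–C6); the ω-chain and then the α-chain are attached; the helpers (lactone, silyl ether, ortho ester) are removed.
4. Stereochemistry: C11 and C12 from the catalyst-controlled anti allylboration, C8 from C12 during ring closure, C9 from β-face hydride delivery, C15 from the chiral-pool allylic alcohol, the E C13=C14 bond from metathesis.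

Key step: step 7

Remark: the γ-hydroxy ketones formed from step 13 onward equilibrate with their cyclic C9–O/C6 hemiketals and are written in the open form (TBS = tert-butyldimethylsilyl; pin = pinacolato).

**Route**

Step 1
Reactants: 1 ethyl (2E,4E)-hexa-2,4-dienoate (ethyl sorbate)
Product: 2 ethyl (2E,4E)-6-bromohexa-2,4-dienoate
Conditions: NBS, AIBN (cat.), PhCl, 85 °C
Reagents that add atoms: N-bromosuccinimide, O=C1CCC(=O)N1Br
Why: Wohl–Ziegler radical bromination takes the only allylic hydrogens, those of the terminal methyl group, and the delocalised pentadienyl radical is brominated at the terminus so that the conjugated (2E,4E)-dienoate is kept.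

Step 2
Reactants: 2 ethyl (2E,4E)-6-bromohexa-2,4-dienoate
Product: 3 ethyl (2E,4E)-6-(4,4,5,5-tetramethyl-1,3,2-dioxaborolan-2-yl)hexa-2,4-dienoate
Conditions: B2pin2, Pd2(dba)3 (2.5 mol %), THF, 60 °C
Reagents that add atoms: bis(pinacolato)diboron, CC1(C)OB(OC1(C)C)B1OC(C)(C)C(C)(C)O1
Why: Miyaura-type allylic borylation, in which zerovalent palladium ionises the allylic bromide and the π-allyl complex is borylated at the unhindered terminus, should give the linear dienylboronate with the conjugation and both E double bonds intact.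

Step 3
Reactants: 3 ethyl (2E,4E)-6-(4,4,5,5-tetramethyl-1,3,2-dioxaborolan-2-yl)hexa-2,4-dienoate; 4 3-[(tert-butyldimethylsilyl)oxy]propanal
Product: 6 ethyl (2E,4R,5R)-7-[(tert-butyldimethylsilyl)oxy]-5-hydroxy-4-vinylhept-2-enoate, via pinacol borate ester of the adduct 5 (not isolated)
Conditions: (S)-TRIP [(S)-3,3'-bis(2,4,6-triisopropylphenyl)-1,1'-binaphthyl-2,2'-diyl hydrogen phosphate] (5 mol %), 4 Å MS, toluene, −30 °C to 0 °C; then H2O
Reagents that add atoms: none
Why: Chiral-phosphoric-acid-catalysed allylboration through a closed chair (Zimmerman–Traxler) transition state joins the γ-carbon of the boronate to the aldehyde with the (E)-γ-alkenyl group and the aldehyde chain both equatorial, which gives the anti (4R,5R) pair (C12, C11), while the catalyst antipode expected to direct the allyl unit to the Si face of the aldehyde fixes the absolute sense.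

Step 4
Reactants: 6 ethyl (2E,4R,5R)-7-[(tert-butyldimethylsilyl)oxy]-5-hydroxy-4-vinylhept-2-enoate
Product: 7 ethyl (2E,4R,5R)-5,7-bis[(tert-butyldimethylsilyl)oxy]-4-vinylhept-2-enoate
Conditions: TBSOTf, 2,6-lutidine, CH2Cl2, −78 °C to 0 °C
Reagents that add atoms: tert-butyldimethylsilyl trifluoromethanesulfonate, CC(C)(C)[Si](C)(C)OS(=O)(=O)C(F)(F)F
Why: Silyl ether protection of the hindered secondary alcohol with the silyl triflate and a non-nucleophilic base masks the C11 hydroxyl without touching either stereocentre.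

Step 5
Reactants: 7 ethyl (2E,4R,5R)-5,7-bis[(tert-butyldimethylsilyl)oxy]-4-vinylhept-2-enoate
Product: 8 ethyl (2E,4R,5R)-5-[(tert-butyldimethylsilyl)oxy]-7-hydroxy-4-vinylhept-2-enoate
Conditions: HF·pyridine, pyridine, THF, 0 °C
Reagents that add atoms: none
Why: Selective desilylation relies on the much faster fluoride cleavage of the unhindered primary silyl ether than of the secondary one next to the branched C12 carbon, under buffered conditions that leave the ester and the stereocentres alone.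

Step 6
Reactants: 8 ethyl (2E,4R,5R)-5-[(tert-butyldimethylsilyl)oxy]-7-hydroxy-4-vinylhept-2-enoate
Product: 9 ethyl (2E,4R,5R)-5-[(tert-butyldimethylsilyl)oxy]-7-oxo-4-vinylhept-2-enoate
Conditions: Dess–Martin periodinane, CH2Cl2, 0 °C to rt
Reagents that add atoms: none
Why: Dess–Martin oxidation converts the primary alcohol into the C9 aldehyde under near-neutral conditions that should neither eliminate the β-silyloxy group nor epimerise the doubly allylic C12 centre.

Step 7
Reactants: 9 ethyl (2E,4R,5R)-5-[(tert-butyldimethylsilyl)oxy]-7-oxo-4-vinylhept-2-enoate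
Product: 11 ethyl 2-[(1R,2R,3R)-3-[(tert-butyldimethylsilyl)oxy]-5-oxo-2-vinylcyclopentyl]acetate, via carbene-bound enaminol of the aldehyde 10 (not isolated)
Conditions: 2-(pentafluorophenyl)-6,7-dihydro-5H-pyrrolo[2,1-c][1,2,4]triazol-2-ium tetrafluoroborate (10 mol %), KN(SiMe3)2 (10 mol %), toluene, 23 °C
Reagents that add atoms: none
Why: Intramolecular Stetter reaction: the triazolylidene adds to the C9 aldehyde and proton transfer gives the enaminol 10, an acyl-anion equivalent whose C9 adds to C8, the β-carbon of the tethered (E)-enoate, after which proton transfer and loss of the carbene give the ketone; the closest known reaction type is the carbene-catalysed cyclisation of 7-oxohept-2-enoates to (2-oxocyclopentyl)acetates. The cyclopentane is closed in the 5-exo-trig mode through the C8–C9 bond, which at the same time creates the 1,4-relation between the C9 and C6 carbonyl groups. The only new stereocentre, C8, is controlled by the neighbouring C12 centre: with the C11 silyloxy and C12 vinyl groups pseudo-equatorial in the forming ring, the enoate should be attacked on the face that leaves the acetate arm trans to the vinyl group (8R). Because C8 ends up α to the new ketone, a cis isomer can also drain to this more stable all-trans ring by enolisation. The step needs chemoselectivity for conjugate acylation over aldol or benzoin pathways and over loss of the β-silyloxy group, and site selectivity for C7=C8 over the isolated vinyl group. The first is secured by the fast five-membered closure under a catalytic, weakly basic carbene at room temperature, the second by the fact that only the ester-conjugated double bond is a Michael acceptor.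

Step 8
Reactants: 11 ethyl 2-[(1R,2R,3R)-3-[(tert-butyldimethylsilyl)oxy]-5-oxo-2-vinylcyclopentyl]acetate
Product: 13 (3aR,4R,5R,6aS)-5-[(tert-butyldimethylsilyl)oxy]-4-vinylhexahydro-2H-cyclopenta[b]furan-2-one, via lithium alkoxide of the cis hydroxy ester 12 (not isolated)
Conditions: Li[HB(s-Bu)3], THF, −78 °C to 0 °C; then aq. NH4Cl
Reagents that add atoms: none
Why: Diastereoselective ketone reduction by the bulky borohydride, which should attack the cyclopentanone from the β face opposite the adjacent C8 acetate arm to give the 9α (9S) alkoxide, is followed by lactonisation of this cis alkoxide onto the ethyl ester, so that C9 is set and the temporary O9–C6 ring is closed in one operation.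

Step 9
Reactants: 13 (3aR,4R,5R,6aS)-5-[(tert-butyldimethylsilyl)oxy]-4-vinylhexahydro-2H-cyclopenta[b]furan-2-one; 14 (S)-oct-1-en-3-ol
Product: 15 (3aR,4R,5R,6aS)-5-[(tert-butyldimethylsilyl)oxy]-4-[(1E,3S)-3-hydroxyoct-1-en-1-yl]hexahydro-2H-cyclopenta[b]furan-2-one
Conditions: 14 (3 equiv), (H2IMes)Cl2Ru(=CH-C6H4-2-O-i-Pr) (second-generation Hoveyda–Grubbs catalyst, 5 mol %), CH2Cl2, 40 °C
Reagents that add atoms: none
Why: Olefin cross-metathesis between the ring vinyl group and the excess secondary allylic alcohol releases ethene and should give the thermodynamically preferred E C13=C14 alkene, the C15 (S) centre coming unchanged from the chiral-pool alcohol.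

Step 10
Reactants: 16 5-bromopentanoyl chloride; 17 (3-methyloxetan-3-yl)methanol
Product: 18 (3-methyloxetan-3-yl)methyl 5-bromopentanoate
Conditions: pyridine, CH2Cl2, 0 °C to rt
Reagents that add atoms: none
Why: Acylation of the primary alcohol by the acid chloride (esterification) is fast and leaves the alkyl bromide and the oxetane untouched.

Step 11
Reactants: 18 (3-methyloxetan-3-yl)methyl 5-bromopentanoate
Product: 19 1-(4-bromobutyl)-4-methyl-2,6,7-trioxabicyclo[2.2.2]octane
Conditions: BF3·OEt2 (0.25 equiv), CH2Cl2, −15 °C to rt; Et3N quench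
Reagents that add atoms: none
Why: Lewis-acid-catalysed oxetanyl ester to bicyclic ortho ester rearrangement, in which the ester carbonyl opens the activated oxetane and the freed alkoxide closes the dioxocarbenium ion, hides the future C1 carboxyl from organolithium reagents.

Step 12
Reactants: 19 1-(4-bromobutyl)-4-methyl-2,6,7-trioxabicyclo[2.2.2]octane
Product: 20 1-(4-iodobutyl)-4-methyl-2,6,7-trioxabicyclo[2.2.2]octane
Conditions: NaI, acetone, 56 °C
Reagents that add atoms: sodium iodide, [Na+].[I-]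
Why: Finkelstein halide exchange (SN2), driven by precipitation of NaBr, provides the primary iodide needed for clean iodine–lithium exchange.

Step 13
Reactants: 15 (3aR,4R,5R,6aS)-5-[(tert-butyldimethylsilyl)oxy]-4-[(1E,3S)-3-hydroxyoct-1-en-1-yl]hexahydro-2H-cyclopenta[b]furan-2-one; 20 1-(4-iodobutyl)-4-methyl-2,6,7-trioxabicyclo[2.2.2]octane
Product: 24 1-[(1R,2R,3R,5S)-3-[(tert-butyldimethylsilyl)oxy]-5-hydroxy-2-[(1E,3S)-3-hydroxyoct-1-en-1-yl]cyclopentyl]-6-(4-methyl-2,6,7-trioxabicyclo[2.2.2]octan-1-yl)hexan-2-one, via alkyllithium from the iodide 21 (not isolated), via lithium C15 alkoxide of the lactone 22 (not isolated), via dilithium salt of the cyclic hemiketal 23 (not isolated)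
Conditions: 20 (1.3 equiv), t-BuLi (2.6 equiv), Et2O–pentane, −78 °C; 15, LiN(SiMe3)2 (1.0 equiv), THF, −78 °C; mix at −78 °C; then aq. NH4Cl
Reagents that add atoms: none
Why: Iodine–lithium exchange gives the ortho-ester-bearing primary alkyllithium, which adds once to the carbonyl of the pre-formed lithium alkoxide of the lactone (nucleophilic addition to a lactone) because the tetrahedral lithium hemiketalate does not collapse at −78 °C, so that work-up releases the C6 ketone carrying the complete α-chain and no stereocentre is affected.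

Step 14
Reactants: 24 1-[(1R,2R,3R,5S)-3-[(tert-butyldimethylsilyl)oxy]-5-hydroxy-2-[(1E,3S)-3-hydroxyoct-1-en-1-yl]cyclopentyl]-6-(4-methyl-2,6,7-trioxabicyclo[2.2.2]octan-1-yl)hexan-2-one
Product: 26 6-keto-prostaglandin F1α (7-[(1R,2R,3R,5S)-3,5-dihydroxy-2-[(1E,3S)-3-hydroxyoct-1-en-1-yl]cyclopentyl]-6-oxoheptanoic acid), via triol monoester of the desilylated acid 25 (not isolated)
Conditions: 48 % aq. HF, MeCN, 0 °C to rt; then LiOH, THF–H2O, rt; then 1 M HCl to pH 4
Reagents that add atoms: water, O; lithium hydroxide, [Li+].[OH-]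
Why: Aqueous acid removes the silyl ether and hydrolyses the bicyclic ortho ester to the monoester of the triol (ortho ester hydrolysis), and saponification of this ester followed by mild acidification frees the carboxylic acid without touching any stereocentre or the C6 ketone.

**Compound list**

1 | ethyl (2E,4E)-hexa-2,4-dienoate (ethyl sorbate) | CCOC(=O)/C=C/C=C/C | starting material
2 | ethyl (2E,4E)-6-bromohexa-2,4-dienoate | CCOC(=O)/C=C/C=C/CBr | intermediate
3 | ethyl (2E,4E)-6-(4,4,5,5-tetramethyl-1,3,2-dioxaborolan-2-yl)hexa-2,4-dienoate | CCOC(=O)/C=C/C=C/CB1OC(C)(C)C(C)(C)O1 | intermediate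
4 | 3-[(tert-butyldimethylsilyl)oxy]propanal | O=CCCO[Si](C)(C)C(C)(C)C | starting material
5 | ethyl (2E,4R,5R)-7-[(tert-butyldimethylsilyl)oxy]-5-[(4,4,5,5-tetramethyl-1,3,2-dioxaborolan-2-yl)oxy]-4-vinylhept-2-enoate | C=C[C@@H]([C@H](OB1OC(C)(C)C(C)(C)O1)CCO[Si](C)(C)C(C)(C)C)/C=C/C(=O)OCC | intermediate
6 | ethyl (2E,4R,5R)-7-[(tert-butyldimethylsilyl)oxy]-5-hydroxy-4-vinylhept-2-enoate | C=C[C@@H]([C@H](O)CCO[Si](C)(C)C(C)(C)C)/C=C/C(=O)OCC | intermediate
7 | ethyl (2E,4R,5R)-5,7-bis[(tert-butyldimethylsilyl)oxy]-4-vinylhept-2-enoate | C=C[C@@H]([C@H](O[Si](C)(C)C(C)(C)C)CCO[Si](C)(C)C(C)(C)C)/C=C/C(=O)OCC | intermediate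
8 | ethyl (2E,4R,5R)-5-[(tert-butyldimethylsilyl)oxy]-7-hydroxy-4-vinylhept-2-enoate | C=C[C@@H]([C@H](O[Si](C)(C)C(C)(C)C)CCO)/C=C/C(=O)OCC | intermediate
9 | ethyl (2E,4R,5R)-5-[(tert-butyldimethylsilyl)oxy]-7-oxo-4-vinylhept-2-enoate | C=C[C@@H]([C@H](O[Si](C)(C)C(C)(C)C)CC=O)/C=C/C(=O)OCC | intermediate
10 | ethyl (2E,4R,5R)-5-[(tert-butyldimethylsilyl)oxy]-7-hydroxy-7-[2-(pentafluorophenyl)-6,7-dihydro-2H-pyrrolo[2,1-c][1,2,4]triazol-3(5H)-ylidene]-4-vinylhept-2-enoate (carbene-bound enaminol) | OC(C[C@@H](O[Si](C)(C)C(C)(C)C)[C@H](C=C)/C=C/C(=O)OCC)=C1N(c2c(F)c(F)c(F)c(F)c2F)N=C2CCCN12 | intermediate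
11 | ethyl 2-[(1R,2R,3R)-3-[(tert-butyldimethylsilyl)oxy]-5-oxo-2-vinylcyclopentyl]acetate | C=C[C@@H]1[C@@H](CC(=O)OCC)C(=O)C[C@H]1O[Si](C)(C)C(C)(C)C | intermediate
12 | lithium alkoxide of ethyl 2-[(1R,2R,3R,5S)-3-[(tert-butyldimethylsilyl)oxy]-5-hydroxy-2-vinylcyclopentyl]acetate | C=C[C@@H]1[C@@H](CC(=O)OCC)[C@@H](O[Li])C[C@H]1O[Si](C)(C)C(C)(C)C | intermediate
13 | (3aR,4R,5R,6aS)-5-[(tert-butyldimethylsilyl)oxy]-4-vinylhexahydro-2H-cyclopenta[b]furan-2-one | C=C[C@@H]1[C@@H](CC(=O)O2)[C@@H]2C[C@H]1O[Si](C)(C)C(C)(C)C | intermediate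
14 | (S)-oct-1-en-3-ol | CCCCC[C@H](O)C=C | starting material
15 | (3aR,4R,5R,6aS)-5-[(tert-butyldimethylsilyl)oxy]-4-[(1E,3S)-3-hydroxyoct-1-en-1-yl]hexahydro-2H-cyclopenta[b]furan-2-one | CCCCC[C@H](O)/C=C/[C@@H]1[C@@H](CC(=O)O2)[C@@H]2C[C@H]1O[Si](C)(C)C(C)(C)C | intermediate
16 | 5-bromopentanoyl chloride | O=C(Cl)CCCCBr | starting material
17 | (3-methyloxetan-3-yl)methanol | CC1(CO)COC1 | starting material
18 | (3-methyloxetan-3-yl)methyl 5-bromopentanoate | O=C(CCCCBr)OCC1(C)COC1 | intermediate
19 | 1-(4-bromobutyl)-4-methyl-2,6,7-trioxabicyclo[2.2.2]octane | BrCCCCC12OCC(C)(CO1)CO2 | intermediate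
20 | 1-(4-iodobutyl)-4-methyl-2,6,7-trioxabicyclo[2.2.2]octane | ICCCCC12OCC(C)(CO1)CO2 | intermediate
21 | [4-(4-methyl-2,6,7-trioxabicyclo[2.2.2]octan-1-yl)butyl]lithium | [Li]CCCCC12OCC(C)(CO1)CO2 | intermediate
22 | lithium C15 alkoxide of lactone 15 | CCCCC[C@H](O[Li])/C=C/[C@@H]1[C@@H](CC(=O)O2)[C@@H]2C[C@H]1O[Si](C)(C)C(C)(C)C | intermediate
23 | dilithium salt (C15 alkoxide, C6 hemiketal alkoxide) of the cyclic hemiketal of 24 | CCCCC[C@H](O[Li])/C=C/[C@@H]1[C@@H](CC(O[Li])(CCCCC34OCC(C)(CO3)CO4)O2)[C@@H]2C[C@H]1O[Si](C)(C)C(C)(C)C | intermediate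
24 | 1-[(1R,2R,3R,5S)-3-[(tert-butyldimethylsilyl)oxy]-5-hydroxy-2-[(1E,3S)-3-hydroxyoct-1-en-1-yl]cyclopentyl]-6-(4-methyl-2,6,7-trioxabicyclo[2.2.2]octan-1-yl)hexan-2-one | CCCCC[C@H](O)/C=C/[C@@H]1[C@@H](CC(=O)CCCCC23OCC(C)(CO2)CO3)[C@@H](O)C[C@H]1O[Si](C)(C)C(C)(C)C | intermediate
25 | 3-hydroxy-2-(hydroxymethyl)-2-methylpropyl 7-[(1R,2R,3R,5S)-3,5-dihydroxy-2-[(1E,3S)-3-hydroxyoct-1-en-1-yl]cyclopentyl]-6-oxoheptanoate | CCCCC[C@H](O)/C=C/[C@@H]1[C@@H](CC(=O)CCCCC(=O)OCC(C)(CO)CO)[C@@H](O)C[C@H]1O | intermediate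
26 | 6-keto-prostaglandin F1α, 7-[(1R,2R,3R,5S)-3,5-dihydroxy-2-[(1E,3S)-3-hydroxyoct-1-en-1-yl]cyclopentyl]-6-oxoheptanoic acid | CCCCC[C@H](O)/C=C/[C@@H]1[C@@H](CC(=O)CCCCC(=O)O)[C@@H](O)C[C@H]1O | target

**Step count and risks**

Total step count: 14. Longest linear sequence: 11 steps (steps 1–9, 13 and 14; steps 10–12 prepare the α-chain reagent).

The three steps most likely to fail:

Step 3. The ester-conjugated dienylboronate is a weaker nucleophile than simple allylboronates. A slow reaction with an uncatalysed background pathway, or boron migration before addition, could erode the enantio- and anti-selectivity that define C11 and C12. The fallback sets out from 4 and comes back at 7 by auxiliary-controlled aldol chemistry. (S)-4-Benzyloxazolidin-2-one is N-acylated (n-BuLi, (E)-but-2-enoyl chloride, THF, −78 °C) to (S)-4-benzyl-3-[(E)-but-2-enoyl]oxazolidin-2-one F1. Its boron dienolate (n-Bu2BOTf, Et3N, CH2Cl2, −78 °C) undergoes the deconjugative Evans syn aldol reaction with 4 to give (S)-4-benzyl-3-[(2S,3R)-5-[(tert-butyldimethylsilyl)oxy]-3-hydroxy-2-vinylpentanoyl]oxazolidin-2-one F2. Silylation (TBSOTf, 2,6-lutidine) gives (S)-4-benzyl-3-[(2S,3R)-3,5-bis[(tert-butyldimethylsilyl)oxy]-2-vinylpentanoyl]oxazolidin-2-one F3. Reductive removal of the auxiliary (LiBH4, MeOH, THF, 0 °C) gives (2R,3R)-3,5-bis[(tert-butyldimethylsilyl)oxy]-2-vinylpentan-1-ol F4. Dess–Martin oxidation gives (2S,3R)-3,5-bis[(tert-butyldimethylsilyl)oxy]-2-vinylpentanal F5. A Wittig reaction with Ph3P=CHCO2Et (CH2Cl2, rt) then gives the (E)-enoate 7.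

Step 7. The basic carbene may cause loss of the silyloxy group from the β-silyloxy aldehyde, or proton loss at the doubly allylic C12–H, faster than the conjugate acylation, and facial selectivity at C8 may be low. The fallback sets out from 9 and comes back at 11, forming the same C8–C9 bond by single-electron umpolung in a neutral medium. SmI2 (THF, MeOH, −78 °C) should effect a ketyl–olefin 5-exo cyclisation onto the enoate to give ethyl 2-[(1R,2R,3R,5R)-3-[(tert-butyldimethylsilyl)oxy]-5-hydroxy-2-vinylcyclopentyl]acetate F6. The hydroxyl is expected trans to the acetate arm, which is of no consequence because Dess–Martin oxidation of either C9 epimer then gives ketone 11.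

Step 9. Metathesis at the hindered, branched ring vinyl group may be slow, so that self-metathesis of the allylic alcohol and ruthenium-hydride isomerisation take over. The fallback sets out from 13 and comes back at 15 by the classical olefination–reduction sequence. Ozonolysis (O3, CH2Cl2, −78 °C; then Me2S) gives (3aR,4R,5R,6aS)-5-[(tert-butyldimethylsilyl)oxy]-2-oxohexahydro-2H-cyclopenta[b]furan-4-carbaldehyde F7. Horner–Wadsworth–Emmons olefination with dimethyl (2-oxoheptyl)phosphonate (LiCl, i-Pr2NEt, MeCN) gives (3aR,4R,5R,6aS)-5-[(tert-butyldimethylsilyl)oxy]-4-[(E)-3-oxooct-1-en-1-yl]hexahydro-2H-cyclopenta[b]furan-2-one F8. Corey–Bakshi–Shibata reduction ((R)-2-methyl-CBS-oxazaborolidine, catecholborane, toluene, −78 °C) should then give the (15S)-alcohol 15.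

Further compounds
F1 | step 3 | (S)-4-benzyl-3-[(E)-but-2-enoyl]oxazolidin-2-one | C/C=C/C(=O)N1[C@@H](Cc2ccccc2)COC1=O
F2 | step 3 | (S)-4-benzyl-3-[(2S,3R)-5-[(tert-butyldimethylsilyl)oxy]-3-hydroxy-2-vinylpentanoyl]oxazolidin-2-one | C=C[C@@H]([C@H](O)CCO[Si](C)(C)C(C)(C)C)C(=O)N1[C@@H](Cc2ccccc2)COC1=O
F3 | step 3 | (S)-4-benzyl-3-[(2S,3R)-3,5-bis[(tert-butyldimethylsilyl)oxy]-2-vinylpentanoyl]oxazolidin-2-one | C=C[C@@H]([C@H](O[Si](C)(C)C(C)(C)C)CCO[Si](C)(C)C(C)(C)C)C(=O)N1[C@@H](Cc2ccccc2)COC1=O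
F4 | step 3 | (2R,3R)-3,5-bis[(tert-butyldimethylsilyl)oxy]-2-vinylpentan-1-ol | C=C[C@@H]([C@H](O[Si](C)(C)C(C)(C)C)CCO[Si](C)(C)C(C)(C)C)CO
F5 | step 3 | (2S,3R)-3,5-bis[(tert-butyldimethylsilyl)oxy]-2-vinylpentanal | C=C[C@@H]([C@H](O[Si](C)(C)C(C)(C)C)CCO[Si](C)(C)C(C)(C)C)C=O
F6 | step 7 | ethyl 2-[(1R,2R,3R,5R)-3-[(tert-butyldimethylsilyl)oxy]-5-hydroxy-2-vinylcyclopentyl]acetate | C=C[C@@H]1[C@@H](CC(=O)OCC)[C@H](O)C[C@H]1O[Si](C)(C)C(C)(C)C
F7 | step 9 | (3aR,4R,5R,6aS)-5-[(tert-butyldimethylsilyl)oxy]-2-oxohexahydro-2H-cyclopenta[b]furan-4-carbaldehyde | O=C[C@@H]1[C@@H](CC(=O)O2)[C@@H]2C[C@H]1O[Si](C)(C)C(C)(C)C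
F8 | step 9 | (3aR,4R,5R,6aS)-5-[(tert-butyldimethylsilyl)oxy]-4-[(E)-3-oxooct-1-en-1-yl]hexahydro-2H-cyclopenta[b]furan-2-one | CCCCCC(=O)/C=C/[C@@H]1[C@@H](CC(=O)O2)[C@@H]2C[C@H]1O[Si](C)(C)C(C)(C)C
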